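The γ-lactone ring (O1, C2 carbonyl, C3, C4, C5) carries an exocyclic carboxyl carbon on C4, next to the carbinol carbon C5: the retron of a Wolff ring contraction. The C4–C5 bond is therefore formed from a six-membered (6R)-4-diazo-oxane-2,5-dione in which the future carboxyl carbon still separates C4 and C5 as a ring ketone. Light expels N2, C5 migrates with retention onto C4, the five-membered lactone closes and the extruded carbon emerges as the C4 ester; base then sets the trans relationship. The oxanedione comes from a 2-acylfuran by asymmetric transfer hydrogenation, Achmatowicz ring expansion, hydrogenation and lactol oxidation. Methylenation at C3 and acetylation finish the synthesis.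

Key step: step 7

Remark: the labels O1, C2, C3, C4 and C5 are those of the target lactone and stay with the same atoms in every precursor. In the oxane names, target C5 is ring position 6 (or 2), and the future carboxyl carbon is the ring ketone carbon.

Step 1
Reactants: 1 ethyl 3-(furan-2-yl)-3-oxopropanoate; 2 12-bromododecan-1-ol
Product: 4 1-(furan-2-yl)-14-hydroxytetradecan-1-one, via alkylated keto ester 3 (not isolated)
Conditions: K2CO3, NaI (cat.), DMSO, 50 °C; then LiCl, H2O, 150 °C
Reagents that add atoms: none
Why: Acetoacetic-ester-type ketone synthesis: the stabilised β-keto ester enolate is C-alkylated by the primary bromide (SN2, iodide catalysis) without touching the free alcohol, and Krapcho dealkoxycarbonylation in the same wet DMSO removes the activating ester, so the thirteen-methylene spacer comes from one enolate carbon plus the twelve carbons of 2.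

Step 2
Reactants: 4 1-(furan-2-yl)-14-hydroxytetradecan-1-one
Product: 5 (1R)-1-(furan-2-yl)tetradecane-1,14-diol
Conditions: RuCl(p-cymene)[(R,R)-TsDPEN] (0.5 mol %), HCO2H–Et3N 5:2, 25 °C
Reagents that add atoms: none
Why: Noyori-type asymmetric transfer hydrogenation: the CH/π contact between the furan and the η6-arene of the (R,R) catalyst directs hydride to one face of the aryl-type ketone and sets the R carbinol centre (future C5), the remote primary alcohol being inert.

Step 3
Reactants: 5 (1R)-1-(furan-2-yl)tetradecane-1,14-diol
Product: 6 (2R)-6-hydroxy-2-(13-hydroxytridecyl)-2H-pyran-3(6H)-one (anomer mixture)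
Conditions: NBS, NaHCO3, NaOAc, THF–H2O 4:1, 0 °C
Reagents that add atoms: water, O
Why: Achmatowicz rearrangement: oxidation of the furan and addition of water open it to the cis-enedione, which the carbinol oxygen re-closes to the six-membered lactol, so furan C2 becomes the ring ketone (future carboxyl carbon) while the carbinol centre is not involved and keeps its configuration.

Step 4
Reactants: 6 (2R)-6-hydroxy-2-(13-hydroxytridecyl)-2H-pyran-3(6H)-one
Product: 7 (2R)-6-hydroxy-2-(13-hydroxytridecyl)oxan-3-one (anomer mixture)
Conditions: H2 (1 atm), 10% Pd/C, EtOAc, 20 °C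
Reagents that add atoms: none
Why: Heterogeneous catalytic hydrogenation saturates the electron-poor enone C=C (future C3–C4) much faster than the ketone or lactol, and removing the alkene first avoids an enedione lactone that could tautomerise to an achiral hydroxypyranone.

Step 5
Reactants: 7 (2R)-6-hydroxy-2-(13-hydroxytridecyl)oxan-3-one
Product: 8 (6R)-6-(13-hydroxytridecyl)oxane-2,5-dione
Conditions: Ag2CO3 on Celite, toluene, 80 °C
Reagents that add atoms: none
Why: Fétizon oxidation: Ag2CO3 on Celite oxidises lactols far faster than isolated primary alcohols under essentially neutral conditions, so the δ-lactone should form without protecting the chain hydroxyl and without enolising the stereocentre.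

Step 6
Reactants: 8 (6R)-6-(13-hydroxytridecyl)oxane-2,5-dione
Product: 10 (6R)-4-diazo-6-(13-hydroxytridecyl)oxane-2,5-dione, via bis(trifluoroacetyl) compound 9 (not isolated)
Conditions: LiN(SiMe3)2 (2.2 equiv), THF, −78 °C; CF3CO2CH2CF3 (2.5 equiv); dilute HCl quench; crude 9, MsN3, Et3N, H2O, MeCN, 20 °C; aq NaHCO3 wash
Reagents that add atoms: methanesulfonyl azide, CS(=O)(=O)N=[N+]=[N-] (the N2 unit); 2,2,2-trifluoroethyl trifluoroacetate, O=C(OCC(F)(F)F)C(F)(F)F (trifluoroacetyl groups of 9 only, lost again)
Why: Detrifluoroacetylative (Regitz-type) diazo transfer: after the alkoxide forms, kinetic deprotonation takes the unhindered ketone α-CH2 (C4) rather than the tertiary oxygen-bearing α-CH or the less acidic lactone α-CH2, C-trifluoroacetylation then makes C4 acidic enough for diazo transfer under Et3N with loss of the trifluoroacetyl group, and the transient primary trifluoroacetate is cleaved by the aqueous base.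

Step 7
Reactants: 10 (6R)-4-diazo-6-(13-hydroxytridecyl)oxane-2,5-dione
Product: 13 methyl (2R,3S)-2-(13-hydroxytridecyl)-5-oxooxolane-3-carboxylate, via ketene 11 (not isolated), via cis ester 12 (not isolated)
Conditions: hν (365 nm), THF–MeOH 9:1, 20 °C; then DBU (0.5 equiv), 20 °C
Reagents that add atoms: methanol, CO
Why: Excitation of the ring-locked s-Z diazoketone expels N2 while the C5–C(=O) bond, antiperiplanar to the C–N2 bond, shifts onto C4 (Wolff rearrangement), so the C4–C5 bond forms, the former ring ketone carbon leaves the ring as ketene 11 and methanol converts it into the ester. The closest known reaction type is the photochemical Wolff ring contraction of 2-diazocyclohexanones and diazo-oxanones to cyclopentane- and oxolane-carboxylates. The five-membered lactone closes by a 1,2-shift through a three-centre transition state, a six-to-five ring contraction rather than an exo or endo attack. C5 migrates with retention, so its R configuration is the one set in step 2. C4 arises by protonation of the ketene hemiacetal, expected mainly anti to the C5 chain (cis ester 12), and DBU then equilibrates this only acidic stereocentre to the more stable trans ester 13, lactone opening by β-elimination being the reverse of a 5-endo-trig closure and therefore slow. The step needs migration to outrun 1,2-hydride shift from C3 and O–H insertion, which the concerted pathway of the locked s-Z geometry and the electron-poor C3–H bonds (alpha to the lactone carbonyl) should secure.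

Step 8
Reactants: 13 methyl (2R,3S)-2-(13-hydroxytridecyl)-5-oxooxolane-3-carboxylate
Product: 14 (2R,3S)-2-(13-hydroxytridecyl)-5-oxooxolane-3-carboxylic acid
Conditions: 6 M HCl, 1,4-dioxane, 100 °C
Reagents that add atoms: water, O
Why: Acid-catalysed ester hydrolysis in a water-rich medium cleaves the methyl ester while the γ-lactone, the thermodynamically preferred ring, persists or re-forms, acid cannot trigger β-elimination, and the trans arrangement is already the stable one.

Step 9
Reactants: 14 (2R,3S)-2-(13-hydroxytridecyl)-5-oxooxolane-3-carboxylic acid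
Product: 16 (2R,3S)-2-(13-hydroxytridecyl)-4-methylidene-5-oxooxolane-3-carboxylic acid, via dicarboxylic acid 15 (not isolated)
Conditions: MeOMgOCO2Me (2 M in DMF, excess), 130 °C; cold 6 M HCl; crude 15, 37% aq HCHO, PhNHMe, NaOAc, AcOH, 20 °C
Reagents that add atoms: formaldehyde, C=O (the methylidene carbon); methoxymagnesium methyl carbonate, COC(=O)O[Mg]OC (CO2 unit of 15 only, lost again)
Why: Carboxylation of the lactone α-carbon C3 through a magnesium chelate followed by decarboxylative Mannich-type methylenation, the established end-game for paraconic acids, in which the C4 carboxylate shields the C4–H from deprotonation and the chain alkoxide or carbonate reverts to the alcohol on acidification.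

Step 10
Reactants: 16 (2R,3S)-2-(13-hydroxytridecyl)-4-methylidene-5-oxooxolane-3-carboxylic acid
Product: 17 (2R,3S)-2-(13-acetoxytridecyl)-4-methylidene-5-oxooxolane-3-carboxylic acid (target)
Conditions: vinyl acetate, immobilised Candida antarctica lipase B, tBuOMe, 30 °C
Reagents that add atoms: vinyl acetate, C=COC(C)=O
Why: Lipase-catalysed irreversible transesterification acetylates the only alcohol, an unhindered primary one, at neutral pH, so the exocyclic alkene should not migrate into the ring and C4 is not epimerised.

Compound list
1 | ethyl 3-(furan-2-yl)-3-oxopropanoate | CCOC(=O)CC(=O)c1ccco1 | starting material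
2 | 12-bromododecan-1-ol | OCCCCCCCCCCCCBr | starting material
3 | ethyl 2-(furan-2-carbonyl)-14-hydroxytetradecanoate (racemic, not isolated) | CCOC(=O)C(CCCCCCCCCCCCO)C(=O)c1ccco1 | intermediate
4 | 1-(furan-2-yl)-14-hydroxytetradecan-1-one | O=C(CCCCCCCCCCCCCO)c1ccco1 | intermediate
5 | (1R)-1-(furan-2-yl)tetradecane-1,14-diol | O[C@H](CCCCCCCCCCCCCO)c1ccco1 | intermediate
6 | (2R)-6-hydroxy-2-(13-hydroxytridecyl)-2H-pyran-3(6H)-one (anomers) | OC1C=CC(=O)[C@@H](CCCCCCCCCCCCCO)O1 | intermediate
7 | (2R)-6-hydroxy-2-(13-hydroxytridecyl)oxan-3-one (anomers) | OC1CCC(=O)[C@@H](CCCCCCCCCCCCCO)O1 | intermediate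
8 | (6R)-6-(13-hydroxytridecyl)oxane-2,5-dione | O=C1CCC(=O)[C@@H](CCCCCCCCCCCCCO)O1 | intermediate
9 | 13-[(2R)-3,6-dioxo-4-(trifluoroacetyl)oxan-2-yl]tridecyl trifluoroacetate (not isolated) | O=C1CC(C(=O)C(F)(F)F)C(=O)[C@@H](CCCCCCCCCCCCCOC(=O)C(F)(F)F)O1 | intermediate
10 | (6R)-4-diazo-6-(13-hydroxytridecyl)oxane-2,5-dione | O=C1CC(=[N+]=[N-])C(=O)[C@@H](CCCCCCCCCCCCCO)O1 | intermediate
11 | (5R)-5-(13-hydroxytridecyl)-4-(oxomethylidene)oxolan-2-one (ketene, not isolated) | O=C=C1CC(=O)O[C@@H]1CCCCCCCCCCCCCO | intermediate
12 | methyl (2R,3R)-2-(13-hydroxytridecyl)-5-oxooxolane-3-carboxylate (cis, not isolated) | O=C1C[C@@H](C(=O)OC)[C@@H](CCCCCCCCCCCCCO)O1 | intermediate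
13 | methyl (2R,3S)-2-(13-hydroxytridecyl)-5-oxooxolane-3-carboxylate (trans) | O=C1C[C@H](C(=O)OC)[C@@H](CCCCCCCCCCCCCO)O1 | intermediate
14 | (2R,3S)-2-(13-hydroxytridecyl)-5-oxooxolane-3-carboxylic acid | O=C1C[C@H](C(=O)O)[C@@H](CCCCCCCCCCCCCO)O1 | intermediate
15 | (4S,5R)-5-(13-hydroxytridecyl)-2-oxooxolane-3,4-dicarboxylic acid (C3 epimers, not isolated) | OC(=O)C1C(=O)O[C@H](CCCCCCCCCCCCCO)[C@H]1C(=O)O | intermediate
16 | (2R,3S)-2-(13-hydroxytridecyl)-4-methylidene-5-oxooxolane-3-carboxylic acid | C=C1C(=O)O[C@H](CCCCCCCCCCCCCO)[C@H]1C(=O)O | intermediate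
17 | (2R,3S)-2-(13-acetoxytridecyl)-4-methylidene-5-oxooxolane-3-carboxylic acid | C=C1C(=O)O[C@H](CCCCCCCCCCCCCOC(C)=O)[C@H]1C(=O)O | target

Total step count: 10. Longest linear sequence: 10 (from 1 or 2 to 17).

Steps most likely to fail

1. Step 7.
- What may go wrong: a free carbene may escape the concerted path, giving hydride shift from C3 or insertion into methanol. The electron-poor, acyloxy-bearing migrating carbon may shift sluggishly. During equilibration, the ester enolate may open the lactone by β-elimination instead of simply reprotonating.
- Fallback: run the ring contraction at the acetal oxidation level, setting out from 7 and returning at 13.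
- Lactol 7 is converted with MeOH, HC(OMe)3 and pyridinium tosylate into (2R)-2-(13-hydroxytridecyl)-6-methoxyoxan-3-one F1.
- The diazo transfer of step 6 then gives (2R)-4-diazo-2-(13-hydroxytridecyl)-6-methoxyoxan-3-one F2. Its migrating carbon bears a donor ether oxygen, and its ring holds no lactone.
- Photolysis in MeOH followed by DBU gives methyl (2R,3S)-2-(13-hydroxytridecyl)-5-methoxyoxolane-3-carboxylate F3, in which β-elimination would need an alkoxide leaving group.
- Peracid oxidation of the cyclic acetal (mCPBA, BF3·OEt2, CH2Cl2) then delivers 13.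

2. Step 6.
- What may go wrong: competing deprotonation at the oxygen-bearing α-carbon or enolate equilibration would erode the configuration of the future C5. The chain alkoxide or the amide base may attack the δ-lactone.
- Fallback: avoid the strong base, setting out from 8 and returning at 10.
- Ketone 8 is condensed with tert-butoxybis(dimethylamino)methane (toluene, 60 °C) at its most acidic CH2 to give the enaminone (4E,6R)-4-[(dimethylamino)methylidene]-6-(13-hydroxytridecyl)oxane-2,5-dione F4.
- F4 is treated with TsN3 in CH2Cl2. Cycloaddition and fragmentation of the triazoline give 10.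

3. Step 9.
- What may go wrong: carboxylation at 130 °C may be slow. The free magnesium alkoxide may start intermolecular transesterification. The exocyclic alkene may drift into the ring during the Mannich stage.
- Fallback: aminomethylation at low temperature, setting out from 14 and returning at 16.
- Acid 14 is converted with LiN(SiMe3)2 (3.3 equiv, THF, −78 °C) into the alkoxide–carboxylate–lactone enolate. This is trapped with dimethylmethylideneammonium iodide to give (2R,3S)-4-[(dimethylamino)methyl]-2-(13-hydroxytridecyl)-5-oxooxolane-3-carboxylic acid F5.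
- Quaternisation with MeI and elimination with aq NaHCO3 give 16.

Further compounds
F1 | step 7 | (2R)-2-(13-hydroxytridecyl)-6-methoxyoxan-3-one (anomers) | COC1CCC(=O)[C@@H](CCCCCCCCCCCCCO)O1
F2 | step 7 | (2R)-4-diazo-2-(13-hydroxytridecyl)-6-methoxyoxan-3-one | COC1CC(=[N+]=[N-])C(=O)[C@@H](CCCCCCCCCCCCCO)O1
F3 | step 7 | methyl (2R,3S)-2-(13-hydroxytridecyl)-5-methoxyoxolane-3-carboxylate (anomers) | COC1C[C@H](C(=O)OC)[C@@H](CCCCCCCCCCCCCO)O1
F4 | step 6 | (4E,6R)-4-[(dimethylamino)methylidene]-6-(13-hydroxytridecyl)oxane-2,5-dione | O=C1C/C(=C\N(C)C)C(=O)[C@@H](CCCCCCCCCCCCCO)O1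
F5 | step 9 | (2R,3S)-4-[(dimethylamino)methyl]-2-(13-hydroxytridecyl)-5-oxooxolane-3-carboxylic acid (C4 epimers) | CN(C)CC1C(=O)O[C@H](CCCCCCCCCCCCCO)[C@H]1C(=O)O
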